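**Retrosynthetic overview**

1. The last bond cut is the ester C–O, giving linoleic acid and keto alcohol 20. The C(=CH2)(CH2)3O arm is then unravelled through ketone 18 and aldehyde 14 to a tert-butyl ester on the ring, with the side-chain ketone masked as a dioxolane.
2. Feature used: the only carbocycle is a cyclobutane, labelled Ca (ring CH carrying the pentenyl arm), Cb (ring CH2), Cc (ring C(CH3)2) and Cd (ring CH carrying the 3-oxobutyl arm). Cc lies 1,3 to Ca, the carbon that can hold an ester, so the ring is what remains when CH3–H is added across the central bond of a 3-methylbicyclo[1.1.0]butane-1-carboxylate whose bridge carbon is Cd.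
3. Key disconnections: Cc–CH3 (homoconjugate methyl addition that cleaves Ca–Cc), then Ca–Cd and Ca–Cc (carbene at Ca adding to the tethered E Cc=Cd alkene of a 2-diazo-4-methylhept-4-enoate).
4. Ring order: both three-membered rings of the bicyclobutane form together; opening of its central bond in the same flask leaves the cyclobutane.
5. The diazo ester comes from 6-methylhept-5-en-2-one (Cb, Cc, Cd, one ring methyl and the whole oxobutyl arm) and tert-butyl acetoacetate (Ca and its ester carbon); methylmagnesium bromide supplies the second ring methyl.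

Key step: step 6

Assumption: Rh2(NTTL)4 is dirhodium tetrakis[N-(1,8-naphthaloyl)-tert-leucinate], a divalent rhodium carboxylate. Its sense of alkene-face selection is established only for aryl-substituted alkenes; the catalyst enantiomer that delivers Cd as in the target is assigned from the first run, and the route is written for it.

**Route**

Step 1
Reactants: 1 6-methylhept-5-en-2-one
Product: 2 2-methyl-2-(4-methylpent-3-en-1-yl)-1,3-dioxolane
Conditions: HOCH2CH2OH, PPTS (cat.), PhMe, reflux, Dean–Stark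
Reagents that add atoms: ethylene glycol, OCCO
Why: Acid-catalysed ketalisation with azeotropic removal of water masks the methyl ketone against the enolate, hydride, Grignard and ylide chemistry ahead, and the mild acid leaves the trisubstituted alkene alone.

Step 2
Reactants: 2 2-methyl-2-(4-methylpent-3-en-1-yl)-1,3-dioxolane
Product: 3 (E)-2-methyl-5-(2-methyl-1,3-dioxolan-2-yl)pent-2-en-1-ol
Conditions: SeO2 (0.5 equiv), tBuOOH, CH2Cl2, 0 °C → rt; then NaBH4, MeOH, 0 °C
Reagents that add atoms: selenium dioxide, O=[Se]=O (oxygen carrier); tert-butyl hydroperoxide, CC(C)(C)OO (terminal oxidant)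
Why: Riley allylic oxidation (ene reaction, then [2,3]-sigmatropic shift) attacks the methyl group trans to the chain of a gem-dimethyl alkene and so fixes the E geometry that later places the arm exo on the bicyclobutane, while NaBH4 returns any over-oxidised enal to 3.

Step 3
Reactants: 3 (E)-2-methyl-5-(2-methyl-1,3-dioxolan-2-yl)pent-2-en-1-ol
Product: 4 2-[(E)-5-bromo-4-methylpent-3-en-1-yl]-2-methyl-1,3-dioxolane
Conditions: CBr4, PPh3, CH2Cl2, 0 °C
Reagents that add atoms: carbon tetrabromide, BrC(Br)(Br)Br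
Why: Appel bromination displaces the activated primary allylic oxygen by SN2 under neutral conditions, so the dioxolane and the E alkene are kept.

Step 4
Reactants: 4 2-[(E)-5-bromo-4-methylpent-3-en-1-yl]-2-methyl-1,3-dioxolane; 5 tert-butyl acetoacetate
Product: 6 tert-butyl (E)-2-acetyl-4-methyl-7-(2-methyl-1,3-dioxolan-2-yl)hept-4-enoate (racemic at C2)
Conditions: NaH, THF, 0 °C → rt (5 in excess)
Reagents that add atoms: none
Why: Acetoacetic ester alkylation, in which the sodium enolate of 5 (in excess to suppress dialkylation) attacks the primary allylic bromide through carbon; the new C2 centre is racemic and is erased in step 5.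

Step 5
Reactants: 6 tert-butyl (E)-2-acetyl-4-methyl-7-(2-methyl-1,3-dioxolan-2-yl)hept-4-enoate
Product: 7 tert-butyl (E)-2-diazo-4-methyl-7-(2-methyl-1,3-dioxolan-2-yl)hept-4-enoate
Conditions: p-ABSA, DBU, MeCN, 0 °C → rt
Reagents that add atoms: 4-acetamidobenzenesulfonyl azide, CC(=O)Nc1ccc(cc1)S(=O)(=O)N=[N+]=[N-]
Why: Regitz-type deacylative diazo transfer, in which the enolate of 6 adds to the sulfonyl azide and the adduct passes its acetyl group to the sulfonamide nitrogen, leaving the diazo ester.

Step 6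
Reactants: 7 tert-butyl (E)-2-diazo-4-methyl-7-(2-methyl-1,3-dioxolan-2-yl)hept-4-enoate; 8 methylmagnesium bromide
Product: 12 tert-butyl (1S,2R)-3,3-dimethyl-2-[2-(2-methyl-1,3-dioxolan-2-yl)ethyl]cyclobutane-1-carboxylate (trans), via bicyclobutane ester 9 (not isolated), via magnesium ester enolate 10 (not isolated), via cis ester 11 (not isolated)
Conditions: Rh2(NTTL)4 (1 mol %, antipode chosen for Cd as in 12), PhMe, −78 °C; then CuBr·SMe2 (30 mol %), PBu3, MeMgBr, THF, −78 → 0 °C; then tBuOH, KOtBu (excess), 0 °C → rt; aq NH4Cl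
Reagents that add atoms: none
Why: Rh2(NTTL)4 (divalent rhodium) expels N2 from 7 and the carbene at Ca adds across the tethered Cc=Cd double bond, an intramolecular [2+1] carbene–alkene addition that makes Ca–Cd and Ca–Cc and so both three-membered rings of bicyclobutane 9, with the arm exo because the alkene is E; the bulky carboxylate ligands, the tert-butyl ester and −78 °C hold back the competing 1,2-hydride shift from Cb. A methylcopper species (monovalent copper, from 8 with CuBr·SMe2 and PBu3) then adds to bridgehead Cc in homoconjugate fashion, breaking the strained Ca–Cc bond to leave the cyclobutane Ca–Cb–Cc–Cd and ester enolate 10; attack at Cc and not Ca is secured by the ester, which stabilises the charge arriving at Ca. The closest known reaction type is the one-flask enantioselective rhodium-catalysed bicyclobutanation of 2-diazopent-4-enoates followed by copper-catalysed homoconjugate Grignard addition, demonstrated on aryl-substituted alkenes with hydrogen at the attacked bridgehead, so the aliphatic trisubstituted alkene and the methyl-bearing bridgehead (which becomes the quaternary Cc) stretch its scope. Cd is set by the catalyst's choice of alkene face and is not touched afterwards. Ca is set on protonation: kinetic delivery of H anti to the Cd arm would give mainly cis ester 11, so the flask is taken through KOtBu/tBuOH, which equilibrates Ca through the enolate to the more stable trans ester 12. The step therefore needs face selectivity (catalyst), cyclopropanation over hydride shift (electron-rich alkene, ligand bulk, low temperature), attack at Cc (ester) and trans at Ca (thermodynamics).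

Step 7
Reactants: 12 tert-butyl (1S,2R)-3,3-dimethyl-2-[2-(2-methyl-1,3-dioxolan-2-yl)ethyl]cyclobutane-1-carboxylate
Product: 13 {(1S,2R)-3,3-dimethyl-2-[2-(2-methyl-1,3-dioxolan-2-yl)ethyl]cyclobutyl}methanol
Conditions: LiAlH4, THF, 0 °C → rt
Reagents that add atoms: none
Why: Hydride reduction of the tert-butyl ester to the primary alcohol, with the dioxolane inert and neither stereocentre touched.

Step 8
Reactants: 13 {(1S,2R)-3,3-dimethyl-2-[2-(2-methyl-1,3-dioxolan-2-yl)ethyl]cyclobutyl}methanol
Product: 14 (1S,2R)-3,3-dimethyl-2-[2-(2-methyl-1,3-dioxolan-2-yl)ethyl]cyclobutane-1-carbaldehyde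
Conditions: Dess–Martin periodinane, pyridine, CH2Cl2, 0 °C → rt
Reagents that add atoms: none
Why: Dess–Martin oxidation stops at the aldehyde under buffered, non-basic conditions, so Ca (now α to the aldehyde and already the stable trans epimer) is not disturbed.

Step 9
Reactants: 14 (1S,2R)-3,3-dimethyl-2-[2-(2-methyl-1,3-dioxolan-2-yl)ethyl]cyclobutane-1-carbaldehyde; 15 (3-bromopropoxy)(tert-butyl)dimethylsilane
Product: 17 4-[(tert-butyldimethylsilyl)oxy]-1-{(1S,2R)-3,3-dimethyl-2-[2-(2-methyl-1,3-dioxolan-2-yl)ethyl]cyclobutyl}butan-1-ol (mixture of carbinol epimers), via Grignard reagent 16 (not isolated)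
Conditions: Mg, THF (15 → 16); then 14, THF, −78 → 0 °C; aq NH4Cl
Reagents that add atoms: none
Why: Grignard formation from the primary bromide and 1,2-addition to the aldehyde builds the rest of the arm; the new carbinol centre forms as a mixture, which does not matter because it is oxidised in step 10.

Step 10
Reactants: 17 4-[(tert-butyldimethylsilyl)oxy]-1-{(1S,2R)-3,3-dimethyl-2-[2-(2-methyl-1,3-dioxolan-2-yl)ethyl]cyclobutyl}butan-1-ol
Product: 18 4-[(tert-butyldimethylsilyl)oxy]-1-{(1S,2R)-3,3-dimethyl-2-[2-(2-methyl-1,3-dioxolan-2-yl)ethyl]cyclobutyl}butan-1-one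
Conditions: Dess–Martin periodinane, pyridine, CH2Cl2, rt
Reagents that add atoms: none
Why: Dess–Martin oxidation of the secondary alcohol converges both carbinol epimers on one ketone without acid or strong base.

Step 11
Reactants: 18 4-[(tert-butyldimethylsilyl)oxy]-1-{(1S,2R)-3,3-dimethyl-2-[2-(2-methyl-1,3-dioxolan-2-yl)ethyl]cyclobutyl}butan-1-one
Product: 19 tert-butyl{[4-{(1S,2R)-3,3-dimethyl-2-[2-(2-methyl-1,3-dioxolan-2-yl)ethyl]cyclobutyl}pent-4-en-1-yl]oxy}dimethylsilane
Conditions: Ph3PCH3Br, KOtBu, THF, 0 °C → reflux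
Reagents that add atoms: methyltriphenylphosphonium bromide, C[P+](c1ccccc1)(c1ccccc1)c1ccccc1.[Br-]
Why: Wittig methylenation installs the 1,1-disubstituted alkene; Ca is α to the ketone, but trans is its stable configuration, so any enolisation by the ylide returns the same epimer.

Step 12
Reactants: 19 tert-butyl{[4-{(1S,2R)-3,3-dimethyl-2-[2-(2-methyl-1,3-dioxolan-2-yl)ethyl]cyclobutyl}pent-4-en-1-yl]oxy}dimethylsilane
Product: 20 4-[(1S,2R)-3,3-dimethyl-2-(3-oxobutyl)cyclobutyl]pent-4-en-1-ol
Conditions: 1 M HCl, THF, 0 °C → rt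
Reagents that add atoms: water, O
Why: Dilute aqueous acid hydrolyses the dioxolane and the primary silyl ether in one operation (acetal and silyl ether hydrolysis) under conditions too mild to protonate the 1,1-disubstituted alkene next to the strained ring.

Step 13
Reactants: 20 4-[(1S,2R)-3,3-dimethyl-2-(3-oxobutyl)cyclobutyl]pent-4-en-1-ol; 21 linoleic acid
Product: 22 4-[(1S,2R)-3,3-dimethyl-2-(3-oxobutyl)cyclobutyl]pent-4-en-1-yl (9Z,12Z)-octadeca-9,12-dienoate (IN0146)
Conditions: DIC, DMAP (cat.), CH2Cl2, 0 °C → rt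
Reagents that add atoms: none
Why: Steglich esterification (carbodiimide activation, DMAP acyl transfer) acylates the primary alcohol at or below room temperature and leaves the ketone, the 1,1-disubstituted alkene and the skipped Z,Z-diene unchanged.

**Compound list**

1 | 6-methylhept-5-en-2-one | CC(=O)CCC=C(C)C | starting material
2 | 2-methyl-2-(4-methylpent-3-en-1-yl)-1,3-dioxolane | CC1(CCC=C(C)C)OCCO1 | intermediate
3 | (E)-2-methyl-5-(2-methyl-1,3-dioxolan-2-yl)pent-2-en-1-ol | OC/C(C)=C/CCC1(C)OCCO1 | intermediate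
4 | 2-[(E)-5-bromo-4-methylpent-3-en-1-yl]-2-methyl-1,3-dioxolane | BrC/C(C)=C/CCC1(C)OCCO1 | intermediate
5 | tert-butyl acetoacetate (tert-butyl 3-oxobutanoate) | CC(=O)CC(=O)OC(C)(C)C | starting material
6 | tert-butyl (E)-2-acetyl-4-methyl-7-(2-methyl-1,3-dioxolan-2-yl)hept-4-enoate (racemic at C2) | CC(=O)C(C/C(C)=C/CCC1(C)OCCO1)C(=O)OC(C)(C)C | intermediate
7 | tert-butyl (E)-2-diazo-4-methyl-7-(2-methyl-1,3-dioxolan-2-yl)hept-4-enoate | CC(C)(C)OC(=O)C(=[N+]=[N-])C/C(C)=C/CCC1(C)OCCO1 | intermediate
8 | methylmagnesium bromide | C[Mg]Br | starting material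
9 | tert-butyl (1S,2S,3S)-3-methyl-2-[2-(2-methyl-1,3-dioxolan-2-yl)ethyl]bicyclo[1.1.0]butane-1-carboxylate (side chain exo; formed in the flask) | CC(C)(C)OC(=O)[C@]12C[C@@]1(C)[C@@H]2CCC3(C)OCCO3 | intermediate
10 | [tert-butoxy{(2S)-3,3-dimethyl-2-[2-(2-methyl-1,3-dioxolan-2-yl)ethyl]cyclobutylidene}methoxy]magnesium bromide (ester enolate, Ca planar; formed in the flask) | CC(C)(C)OC(O[Mg]Br)=C1CC(C)(C)[C@@H]1CCC2(C)OCCO2 | intermediate
11 | tert-butyl (1R,2R)-3,3-dimethyl-2-[2-(2-methyl-1,3-dioxolan-2-yl)ethyl]cyclobutane-1-carboxylate (cis; formed in the flask) | CC(C)(C)OC(=O)[C@@H]1CC(C)(C)[C@@H]1CCC2(C)OCCO2 | intermediate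
12 | tert-butyl (1S,2R)-3,3-dimethyl-2-[2-(2-methyl-1,3-dioxolan-2-yl)ethyl]cyclobutane-1-carboxylate (trans) | CC(C)(C)OC(=O)[C@H]1CC(C)(C)[C@@H]1CCC2(C)OCCO2 | intermediate
13 | {(1S,2R)-3,3-dimethyl-2-[2-(2-methyl-1,3-dioxolan-2-yl)ethyl]cyclobutyl}methanol | OC[C@H]1CC(C)(C)[C@@H]1CCC2(C)OCCO2 | intermediate
14 | (1S,2R)-3,3-dimethyl-2-[2-(2-methyl-1,3-dioxolan-2-yl)ethyl]cyclobutane-1-carbaldehyde | O=C[C@H]1CC(C)(C)[C@@H]1CCC2(C)OCCO2 | intermediate
15 | (3-bromopropoxy)(tert-butyl)dimethylsilane | CC(C)(C)[Si](C)(C)OCCCBr | starting material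
16 | {3-[(tert-butyldimethylsilyl)oxy]propyl}magnesium bromide (formed in the flask) | CC(C)(C)[Si](C)(C)OCCC[Mg]Br | intermediate
17 | 4-[(tert-butyldimethylsilyl)oxy]-1-{(1S,2R)-3,3-dimethyl-2-[2-(2-methyl-1,3-dioxolan-2-yl)ethyl]cyclobutyl}butan-1-ol (carbinol epimers) | CC(C)(C)[Si](C)(C)OCCCC(O)[C@H]1CC(C)(C)[C@@H]1CCC2(C)OCCO2 | intermediate
18 | 4-[(tert-butyldimethylsilyl)oxy]-1-{(1S,2R)-3,3-dimethyl-2-[2-(2-methyl-1,3-dioxolan-2-yl)ethyl]cyclobutyl}butan-1-one | CC(C)(C)[Si](C)(C)OCCCC(=O)[C@H]1CC(C)(C)[C@@H]1CCC2(C)OCCO2 | intermediate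
19 | tert-butyl{[4-{(1S,2R)-3,3-dimethyl-2-[2-(2-methyl-1,3-dioxolan-2-yl)ethyl]cyclobutyl}pent-4-en-1-yl]oxy}dimethylsilane | C=C(CCCO[Si](C)(C)C(C)(C)C)[C@H]1CC(C)(C)[C@@H]1CCC2(C)OCCO2 | intermediate
20 | 4-[(1S,2R)-3,3-dimethyl-2-(3-oxobutyl)cyclobutyl]pent-4-en-1-ol | C=C(CCCO)[C@H]1CC(C)(C)[C@@H]1CCC(C)=O | intermediate
21 | linoleic acid, (9Z,12Z)-octadeca-9,12-dienoic acid | OC(=O)CCCCCCC/C=C\C/C=C\CCCCC | starting material
22 | 4-[(1S,2R)-3,3-dimethyl-2-(3-oxobutyl)cyclobutyl]pent-4-en-1-yl (9Z,12Z)-octadeca-9,12-dienoate (IN0146) | C=C(CCCOC(=O)CCCCCCC/C=C\C/C=C\CCCCC)[C@H]1CC(C)(C)[C@@H]1CCC(C)=O | target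

**Step count**

Total steps: 13. Longest linear sequence: 13 steps (1 → 22); compounds 5, 8, 15 and 21 are bought.

**Steps most likely to fail**

Step 6 (key step). What may go wrong:
- 1,2-hydride shift from Cb in the rhodium carbene may outrun addition to the alkene.
- Face discrimination may be weak for an aliphatic trisubstituted alkene.
- Methyl transfer to the already substituted bridgehead Cc may be slow enough for the bicyclobutane to decompose.
- Equilibration at Ca may stall.

Fallback, setting out from 2 and coming back at 14: the trisubstituted alkene of ketal 2 serves directly as Cc=Cd in a catalytic enantioselective [2+2] cycloaddition with 2,2,2-trifluoroethyl buta-2,3-dienoate (C=C=CC(=O)OCC(F)(F)F). The catalyst is an AlBr3-activated chiral B-aryl oxazaborolidine derived from diphenylprolinol (CH2Cl2, low temperature), with the antipode chosen for Cd as in 12. The less substituted alkene carbon Cd should bond to the central allene carbon, which becomes Ca, giving 2,2,2-trifluoroethyl 2-{(2S)-3,3-dimethyl-2-[2-(2-methyl-1,3-dioxolan-2-yl)ethyl]cyclobutylidene}acetate F1; the dioxolane is a competing Lewis base and may call for more activator. Ozonolysis (O3, CH2Cl2, −78 °C; Me2S) then gives (2S)-3,3-dimethyl-2-[2-(2-methyl-1,3-dioxolan-2-yl)ethyl]cyclobutan-1-one F2. Because Cd is now α to a ketone, only non-basic operations follow. Methylenation with Cp2Ti(μ-Cl)(μ-CH2)AlMe2 gives 2-{2-[(1S)-2,2-dimethyl-4-methylidenecyclobutyl]ethyl}-2-methyl-1,3-dioxolane F3. Hydroboration–oxidation (9-BBN; NaOH, H2O2) delivers H to Ca anti to the Cd arm and so gives mainly {(1R,2R)-3,3-dimethyl-2-[2-(2-methyl-1,3-dioxolan-2-yl)ethyl]cyclobutyl}methanol F4. Dess–Martin oxidation gives (1R,2R)-3,3-dimethyl-2-[2-(2-methyl-1,3-dioxolan-2-yl)ethyl]cyclobutane-1-carbaldehyde F5, and K2CO3 in MeOH epimerises Ca to the trans aldehyde 14.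

Step 2. What may go wrong: over-oxidation past the alcohol, incomplete conversion, and partial hydrolysis of the dioxolane by the acidic selenium species.

Fallback, setting out from 2 and coming back at 3: the E allylic alcohol is built by olefination instead of C–H oxidation. Ozonolysis of 2 (O3, CH2Cl2, −78 °C; PPh3) removes the isopropylidene group to give 3-(2-methyl-1,3-dioxolan-2-yl)propanal F6. Wittig reaction with the stabilised ylide ethyl 2-(triphenylphosphoranylidene)propanoate (CCOC(=O)C(C)=P(c1ccccc1)(c1ccccc1)c1ccccc1; PhMe, rt → 80 °C) should give ethyl (E)-2-methyl-5-(2-methyl-1,3-dioxolan-2-yl)pent-2-enoate F7, E by the usual preference of stabilised ylides. Reduction with iBu2AlH (CH2Cl2, −78 °C) gives 3.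

Step 5. What may go wrong: slow loss of the acetyl group from the hindered azide adduct, and decomposition or intramolecular dipolar cycloaddition of the diazo group onto the tethered alkene during a long reaction or isolation.

Fallback, setting out from 4 and coming back at 7: the acetoacetate is replaced by a simple ester with a more labile activating group. The lithium enolate of tert-butyl acetate (LiN(iPr)2, THF, −78 °C) is alkylated with bromide 4 to give tert-butyl (E)-4-methyl-7-(2-methyl-1,3-dioxolan-2-yl)hept-4-enoate F8. Its enolate (LiN(SiMe3)2, THF, −78 °C) is acylated with 2,2,2-trifluoroethyl trifluoroacetate to tert-butyl (E)-4-methyl-7-(2-methyl-1,3-dioxolan-2-yl)-2-(2,2,2-trifluoroacetyl)hept-4-enoate F9. F9 is not isolated but treated with p-ABSA, Et3N and water in MeCN; the trifluoroacetyl group leaves far more readily than acetyl, giving 7 in a shorter, colder reaction.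

Further compounds
F1 | step 6 | 2,2,2-trifluoroethyl 2-{(2S)-3,3-dimethyl-2-[2-(2-methyl-1,3-dioxolan-2-yl)ethyl]cyclobutylidene}acetate | FC(F)(F)COC(=O)C=C1CC(C)(C)[C@@H]1CCC2(C)OCCO2
F2 | step 6 | (2S)-3,3-dimethyl-2-[2-(2-methyl-1,3-dioxolan-2-yl)ethyl]cyclobutan-1-one | O=C1CC(C)(C)[C@@H]1CCC2(C)OCCO2
F3 | step 6 | 2-{2-[(1S)-2,2-dimethyl-4-methylidenecyclobutyl]ethyl}-2-methyl-1,3-dioxolane | C=C1CC(C)(C)[C@@H]1CCC2(C)OCCO2
F4 | step 6 | {(1R,2R)-3,3-dimethyl-2-[2-(2-methyl-1,3-dioxolan-2-yl)ethyl]cyclobutyl}methanol (cis) | OC[C@@H]1CC(C)(C)[C@@H]1CCC2(C)OCCO2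
F5 | step 6 | (1R,2R)-3,3-dimethyl-2-[2-(2-methyl-1,3-dioxolan-2-yl)ethyl]cyclobutane-1-carbaldehyde (cis) | O=C[C@@H]1CC(C)(C)[C@@H]1CCC2(C)OCCO2
F6 | step 2 | 3-(2-methyl-1,3-dioxolan-2-yl)propanal | CC1(CCC=O)OCCO1
F7 | step 2 | ethyl (E)-2-methyl-5-(2-methyl-1,3-dioxolan-2-yl)pent-2-enoate | CCOC(=O)/C(C)=C/CCC1(C)OCCO1
F8 | step 5 | tert-butyl (E)-4-methyl-7-(2-methyl-1,3-dioxolan-2-yl)hept-4-enoate | CC(C)(C)OC(=O)CC/C(C)=C/CCC1(C)OCCO1
F9 | step 5 | tert-butyl (E)-4-methyl-7-(2-methyl-1,3-dioxolan-2-yl)-2-(2,2,2-trifluoroacetyl)hept-4-enoate | CC(C)(C)OC(=O)C(C(=O)C(F)(F)F)C/C(C)=C/CCC1(C)OCCO1
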